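Amounts came first. A mono adduct holds one coupling partner and a double product two, so I reckoned each flask by what its charge can pay for. East has 3.00 as its partner number E, the coupling partner charged per starting material charged. By this count, which reckons every starting material as taking up coupling partner, the crossing lay at E = 2: below it the coupling partner was the limiting reagent, above it the starting material was.

| setting | violet | teal | north | east | north-west |
|---|---|---|---|---|---|
| starting material | 0.20 M | 0.20 M | 0.20 M | 0.20 M | 0.20 M |
| coupling partner | 0.12 M | 0.46 M | 0.160 M | 0.600 M | 0.400 M |
| remark | run made earlier | run made earlier |  |  |  |
| time |  |  | 40 min | 40 min | 40 min |

- violet (time / min: double product / %, mono adduct / %): 6.00: 14, 29; 12.0: 13, 24; 15.0: 13, 26; 25.0: 16, 30; 30.0: 18, 27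
- teal (time / min: double product / %, mono adduct / %): 2.50: 96, 0; 8.00: 97, 0; 12.0: 96, 0; 20.0: 98, 2; 30.0: 96, 0

(readings scatter by 2 percentage points)

- which of these holds the largest part of the starting material at the end of north (double product / mono adduct / starting material)
- which of these holds the largest part of the starting material at the end of east (double product / mono adduct / starting material)
- which of these holds the largest part of the starting material at the end of north-west (double product / mono adduct / starting material)
- how much double product is there at the end of east, in percent of the starting material charged

The starting material stood at 0.20 M in violet, teal, north, east and north-west, so the partner charge was the setting to turn. In violet that charge was worth 60.0% of the starting material, and the last reading of mono adduct plus twice double product came to 63.0%, close to it for a sum of readings that each scatter by 2 percentage points. Teal, with E at 2.30, sat above the crossing and showed double product at 96%.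

Time I turned next. Teal read 96% double product at 2.50 min and 96% at 30.0 min, and violet read 29% mono adduct at 6.00 min and 27% at 30.0 min, so I gave the 40 min of the new flasks little weight.

By this count north, at 0.800, should show mono adduct plus twice double product near 80.0%. North-west, at 2.00, sits on the crossing, and east lies above it, so I expected east to read like teal. The count does not say what holds the rest of north, as neither violet nor teal read starting material.

The forecast named starting material for north, double product for east and double product for north-west, with 97% double product in east. For north it gave 45% starting material, “so starting material is largest”.

East gave 97.0% double product. North held 1.63% starting material at 40.0 min beside 43.5% self-condensation product, and its mono adduct, at 29.8%, led the three asked.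

    coupling partner + mono adduct → double product + by-product (k = 0.930 M⁻¹ s⁻¹)
    starting material + coupling partner → mono adduct + by-product (k = 0.780 M⁻¹ s⁻¹)
    2 starting material → self-condensation product (k = 0.0610 M⁻¹ s⁻¹)

East, with E at 3.00, took up 1.94 equiv. The flask like east but with 0.34 M of starting material has E at 1.76, below the crossing, and there mono adduct plus twice double product came to 176% of the starting material charged.

The data were generated by integration for an exercise; scatter was added.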